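The pyridine ring is disconnected at N1–C6. Its N1, C2 (with the carboxyl) and C3 are the nitrogen, alpha and beta carbons of aspartic acid, whose side-chain carbonyl is C4; C5 (with OMe) and C6 come from a thiazol-4-yl methoxymethyl ketone. The key step lets the liberated amine of a delta-amino-2-methoxy-1,3-diketone condense with the C6 carbonyl next to the thiazole, closing the ring as a 2,3-dihydro-4-pyridone, which DDQ aromatises in the same flask to the 4-hydroxypicolinate. The precursor is the hydrochloride of the methyl ester of this amino diketone, carrying the complete (S)-6-hydroxyheptylthiazole. O-Methylation and saponification finish the synthesis.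

Key step: step 8

Remark: C5 of the 2-methoxy-1,3-diketones is configurationally labile (keto–enol mixture, both epimers) and is drawn without configuration; the aspartate centre is carried as (S) but is erased in step 8, so its integrity is of no consequence.

Step 1
Reactants: 1 (S)-propylene oxide [(2S)-2-methyloxirane]; 2 but-3-en-1-ylmagnesium bromide
Product: 3 (2S)-hept-6-en-2-ol
Conditions: CuI (10 mol %), THF, −40 → 0 °C; aq NH4Cl
Reagents that add atoms: none
Why: Copper-catalysed SN2 opening of the epoxide by the Grignard reagent occurs at the unsubstituted CH2, so the C–O stereocentre of 1 is not touched and is carried over as (S).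

Step 2
Reactants: 3 (2S)-hept-6-en-2-ol
Product: 4 tert-butyl{[(2S)-hept-6-en-2-yl]oxy}dimethylsilane
Conditions: TBSCl, imidazole, CH2Cl2, 0 °C → rt
Reagents that add atoms: tert-butyldimethylsilyl chloride (TBSCl), CC(C)(C)[Si](C)(C)Cl
Why: Standard silyl ether protection of a secondary alcohol masks the hydroxyl for the organometallic and enolate steps that follow.

Step 3
Reactants: 4 tert-butyl{[(2S)-hept-6-en-2-yl]oxy}dimethylsilane; 5 2,4-dibromo-1,3-thiazole
Product: 7 4-bromo-2-[(6S)-6-{[tert-butyl(dimethyl)silyl]oxy}heptyl]-1,3-thiazole, via B-alkyl-9-BBN borane 6 (not isolated)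
Conditions: 9-BBN, THF, rt; then 5 (1.2 equiv), PdCl2(dppf) (5 mol %), K3PO4 (3 M aq), DMF, 50 °C
Reagents that add atoms: none
Why: Anti-Markovnikov hydroboration of the terminal alkene is followed by B-alkyl Suzuki–Miyaura coupling, in which zerovalent palladium inserts into the more electron-poor C2–Br bond of 5 much faster than into C4–Br, so only the 2-position should be alkylated.

Step 4
Reactants: 7 4-bromo-2-[(6S)-6-{[tert-butyl(dimethyl)silyl]oxy}heptyl]-1,3-thiazole; 8 N,2-dimethoxy-N-methylacetamide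
Product: 10 1-{2-[(6S)-6-{[tert-butyl(dimethyl)silyl]oxy}heptyl]-1,3-thiazol-4-yl}-2-methoxyethan-1-one, via 4-lithiothiazole 9 (not isolated)
Conditions: n-BuLi, Et2O, −78 °C; then 8, −78 → 0 °C; aq NH4Cl
Reagents that add atoms: none
Why: Bromine–lithium exchange at C4 is faster at −78 °C than deprotonation of the ring or of the side chain, and the Weinreb ketone synthesis stops at the chelated tetrahedral adduct, so the methoxymethyl ketone should form without over-addition.

Step 5
Reactants: 11 N-Boc-L-aspartic acid 1-methyl ester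
Product: 12 methyl (2S)-4-(1H-benzotriazol-1-yl)-2-[(tert-butoxycarbonyl)amino]-4-oxobutanoate
Conditions: 1H-benzotriazole, EDC·HCl, CH2Cl2, 0 °C → rt
Reagents that add atoms: 1H-benzotriazole, c1ccc2[nH]nnc2c1
Why: Carbodiimide coupling converts the free side-chain acid into a stable, isolable N-acylbenzotriazole, an acyl donor suited to C-acylation without a strong base.

Step 6
Reactants: 10 1-{2-[(6S)-6-{[tert-butyl(dimethyl)silyl]oxy}heptyl]-1,3-thiazol-4-yl}-2-methoxyethan-1-one; 12 methyl (2S)-4-(1H-benzotriazol-1-yl)-2-[(tert-butoxycarbonyl)amino]-4-oxobutanoate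
Product: 13 methyl (2S)-2-[(tert-butoxycarbonyl)amino]-6-{2-[(6S)-6-{[tert-butyl(dimethyl)silyl]oxy}heptyl]-1,3-thiazol-4-yl}-5-methoxy-4,6-dioxohexanoate
Conditions: MgBr2·OEt2 (2.5 equiv), i-Pr2NEt (3 equiv), 12 (1.3 equiv), CH2Cl2, rt; aq citric acid
Reagents that add atoms: none
Why: In this soft enolisation, MgBr2 chelated by the ketone and its alpha-methoxy oxygen lets the amine base form the magnesium enolate at the only enolisable position, which is C-acylated by 12 (crossed Claisen-type acylation) and held as the magnesium diketonate, while the carbamate N–H and the silyl ether are left alone by the weak base.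

Step 7
Reactants: 13 methyl (2S)-2-[(tert-butoxycarbonyl)amino]-6-{2-[(6S)-6-{[tert-butyl(dimethyl)silyl]oxy}heptyl]-1,3-thiazol-4-yl}-5-methoxy-4,6-dioxohexanoate
Product: 14 methyl (2S)-2-amino-6-{2-[(6S)-6-hydroxyheptyl]-1,3-thiazol-4-yl}-5-methoxy-4,6-dioxohexanoate hydrochloride
Conditions: HCl (4 M in 1,4-dioxane), H2O (5 equiv), 0 °C → rt; evaporation, trituration with Et2O
Reagents that add atoms: hydrogen chloride, Cl
Why: Acidolysis removes the Boc group (as isobutene and CO2) and the secondary TBS ether in one operation, and the amine is held as its ammonium salt so that it can neither condense nor eliminate before step 8.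

Step 8
Reactants: 14 methyl (2S)-2-amino-6-{2-[(6S)-6-hydroxyheptyl]-1,3-thiazol-4-yl}-5-methoxy-4,6-dioxohexanoate hydrochloride
Product: 17 methyl 4-hydroxy-6-{2-[(6S)-6-hydroxyheptyl]-1,3-thiazol-4-yl}-5-methoxypyridine-2-carboxylate, via free amino diketone 15 (not isolated), via 2,3-dihydro-4-pyridone 16 (not isolated)
Conditions: NaOAc (1.5 equiv), AcOH (2 equiv), 4 Å MS, MeCN (0.02 M), rt → 45 °C; then DDQ (1.1 equiv), 0 °C → rt
Reagents that add atoms: none
Why: NaOAc frees the amine of 14, which adds to the C6 ketone (the carbonyl on C4 of the thiazole) and loses water, so that N1–C6 is formed and the ring closes as a cyclic vinylogous amide; tautomerisation to the 4-hydroxy-1,2-dihydropyridine then lets DDQ take a hydride from C2 and, after loss of a proton, leave the aromatic 4-hydroxypyridine. The closest known reaction type is the cyclocondensation of delta-amino-1,3-dicarbonyl compounds to 2,3-dihydro-4-pyridones followed by quinone dehydrogenation to 4-pyridones. The ring closure is a 6-exo-trig addition of nitrogen to the C6 carbonyl followed by dehydration. No stereocentre is created: C2 and C5 both become sp2, so the C5 epimers converge and the remote (S)-carbinol is untouched. The step needs nitrogen to attack C6 and not C4, and to do so faster than loss of ammonia by beta-elimination or intermolecular condensation; attack at C4 would give a four-membered ring, the acetate buffer keeps the medium too weakly basic for E1cB elimination through the C3 enolate, and dilution disfavours dimerisation. DDQ should not oxidise the unactivated secondary alcohol or the thiazole.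

Step 9
Reactants: 17 methyl 4-hydroxy-6-{2-[(6S)-6-hydroxyheptyl]-1,3-thiazol-4-yl}-5-methoxypyridine-2-carboxylate
Product: 18 methyl 6-{2-[(6S)-6-hydroxyheptyl]-1,3-thiazol-4-yl}-4,5-dimethoxypyridine-2-carboxylate
Conditions: MeI (1.5 equiv), K2CO3 (2 equiv), DMF, rt
Reagents that add atoms: iodomethane, CI
Why: In this Williamson-type alkylation of the ambident pyridinolate, N1 is flanked by the ester at C2 and the thiazole at C6, so methylation should go to oxygen, and K2CO3 does not deprotonate the aliphatic secondary alcohol.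

Step 10
Reactants: 18 methyl 6-{2-[(6S)-6-hydroxyheptyl]-1,3-thiazol-4-yl}-4,5-dimethoxypyridine-2-carboxylate
Product: 19 6-{2-[(6S)-6-hydroxyheptyl]-1,3-thiazol-4-yl}-4,5-dimethoxypyridine-2-carboxylic acid (CNP0267511.1)
Conditions: LiOH·H2O (3 equiv), THF/H2O, rt; then 1 M HCl to pH 3–4
Reagents that add atoms: lithium hydroxide, [Li+].[OH-]
Why: Saponification of the methyl picolinate leaves the thiazole, the two aryl methyl ethers and the carbinol stereocentre untouched at room temperature.

Compound list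
1 | (S)-propylene oxide, (2S)-2-methyloxirane | C[C@H]1CO1 | starting material
2 | but-3-en-1-ylmagnesium bromide (commercial THF solution) | C=CCC[Mg]Br | starting material
3 | (2S)-hept-6-en-2-ol | C=CCCC[C@H](C)O | intermediate
4 | tert-butyl{[(2S)-hept-6-en-2-yl]oxy}dimethylsilane | C=CCCC[C@H](C)O[Si](C)(C)C(C)(C)C | intermediate
5 | 2,4-dibromo-1,3-thiazole | Brc1csc(Br)n1 | starting material
6 | 9-[(6S)-6-{[tert-butyl(dimethyl)silyl]oxy}heptyl]-9-borabicyclo[3.3.1]nonane | B1(CCCCC[C@H](C)O[Si](C)(C)C(C)(C)C)C2CCCC1CCC2 | intermediate (not isolated)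
7 | 4-bromo-2-[(6S)-6-{[tert-butyl(dimethyl)silyl]oxy}heptyl]-1,3-thiazole | Brc1csc(CCCCC[C@H](C)O[Si](C)(C)C(C)(C)C)n1 | intermediate
8 | N,2-dimethoxy-N-methylacetamide | COCC(=O)N(C)OC | starting material
9 | {2-[(6S)-6-{[tert-butyl(dimethyl)silyl]oxy}heptyl]-1,3-thiazol-4-yl}lithium | [Li]c1csc(CCCCC[C@H](C)O[Si](C)(C)C(C)(C)C)n1 | intermediate (not isolated)
10 | 1-{2-[(6S)-6-{[tert-butyl(dimethyl)silyl]oxy}heptyl]-1,3-thiazol-4-yl}-2-methoxyethan-1-one | COCC(=O)c1csc(CCCCC[C@H](C)O[Si](C)(C)C(C)(C)C)n1 | intermediate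
11 | N-Boc-L-aspartic acid 1-methyl ester | COC(=O)[C@H](CC(=O)O)NC(=O)OC(C)(C)C | starting material
12 | methyl (2S)-4-(1H-benzotriazol-1-yl)-2-[(tert-butoxycarbonyl)amino]-4-oxobutanoate | COC(=O)[C@H](CC(=O)n1nnc2ccccc21)NC(=O)OC(C)(C)C | intermediate
13 | methyl (2S)-2-[(tert-butoxycarbonyl)amino]-6-{2-[(6S)-6-{[tert-butyl(dimethyl)silyl]oxy}heptyl]-1,3-thiazol-4-yl}-5-methoxy-4,6-dioxohexanoate | COC(=O)[C@H](CC(=O)C(OC)C(=O)c1csc(CCCCC[C@H](C)O[Si](C)(C)C(C)(C)C)n1)NC(=O)OC(C)(C)C | intermediate
14 | methyl (2S)-2-amino-6-{2-[(6S)-6-hydroxyheptyl]-1,3-thiazol-4-yl}-5-methoxy-4,6-dioxohexanoate hydrochloride | COC(=O)[C@@H](N)CC(=O)C(OC)C(=O)c1csc(CCCCC[C@H](C)O)n1.Cl | intermediate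
15 | methyl (2S)-2-amino-6-{2-[(6S)-6-hydroxyheptyl]-1,3-thiazol-4-yl}-5-methoxy-4,6-dioxohexanoate (free amine) | COC(=O)[C@@H](N)CC(=O)C(OC)C(=O)c1csc(CCCCC[C@H](C)O)n1 | intermediate (not isolated)
16 | methyl (2S)-6-{2-[(6S)-6-hydroxyheptyl]-1,3-thiazol-4-yl}-5-methoxy-4-oxo-1,2,3,4-tetrahydropyridine-2-carboxylate | COC(=O)[C@@H]1CC(=O)C(OC)=C(c2csc(CCCCC[C@H](C)O)n2)N1 | intermediate (not isolated)
17 | methyl 4-hydroxy-6-{2-[(6S)-6-hydroxyheptyl]-1,3-thiazol-4-yl}-5-methoxypyridine-2-carboxylate | COC(=O)c1cc(O)c(OC)c(-c2csc(CCCCC[C@H](C)O)n2)n1 | intermediate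
18 | methyl 6-{2-[(6S)-6-hydroxyheptyl]-1,3-thiazol-4-yl}-4,5-dimethoxypyridine-2-carboxylate | COC(=O)c1cc(OC)c(OC)c(-c2csc(CCCCC[C@H](C)O)n2)n1 | intermediate
19 | 6-{2-[(6S)-6-hydroxyheptyl]-1,3-thiazol-4-yl}-4,5-dimethoxypyridine-2-carboxylic acid | COc1cc(C(=O)O)nc(-c2csc(CCCCC[C@H](C)O)n2)c1OC | target

Total step count: 10. Longest linear sequence: 9 steps (steps 1–4 and 6–10); step 5 is a one-step side branch.

Steps most likely to fail

Step 8. Loss of ammonia by beta-elimination from the beta-amino ketone, or intermolecular condensation, may outrun ring closure, and the dehydrogenation may stall or over-oxidise. The fallback builds the same pyridine from a 1,3,5-tricarbonyl compound and ammonia, a classical 4-pyridone synthesis, and sets out from 10. C-Acetylation of 10 with 1-acetylbenzotriazole under the conditions of step 6 should give 1-{2-[(6S)-6-{[tert-butyl(dimethyl)silyl]oxy}heptyl]-1,3-thiazol-4-yl}-2-methoxybutane-1,3-dione F1. Its dianion (LiN(i-Pr)2, 2.5 equiv, THF, −78 °C) should be acylated at the terminal methyl by dimethyl oxalate to give methyl 6-{2-[(6S)-6-{[tert-butyl(dimethyl)silyl]oxy}heptyl]-1,3-thiazol-4-yl}-5-methoxy-2,4,6-trioxohexanoate F2. Heating with NH4OAc in MeOH/AcOH should close the ring to methyl 6-{2-[(6S)-6-{[tert-butyl(dimethyl)silyl]oxy}heptyl]-1,3-thiazol-4-yl}-4-hydroxy-5-methoxypyridine-2-carboxylate F3. HCl in MeOH then removes the silyl ether, and the route is rejoined at 17.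

Step 6. Enolisation of 10 may be slow, so that O-acylation, beta-elimination of the carbamate from the acyl donor, or retro-Claisen cleavage of the 2-methoxy-1,3-diketone on work-up intervene. The fallback makes the C4–C5 bond by an aldol addition and sets out from 10. Ozonolysis (O3, CH2Cl2, −78 °C; Me2S) of commercial methyl N-Boc-L-allylglycinate should give methyl (2S)-2-[(tert-butoxycarbonyl)amino]-4-oxobutanoate F4. Addition of the lithium enolate of 10 (LiN(SiMe3)2, THF, −78 °C) to this aldehyde should give methyl (2S)-2-[(tert-butoxycarbonyl)amino]-6-{2-[(6S)-6-{[tert-butyl(dimethyl)silyl]oxy}heptyl]-1,3-thiazol-4-yl}-4-hydroxy-5-methoxy-6-oxohexanoate F5 as a mixture of diastereomers, which is of no consequence. Oxidation with Dess–Martin periodinane (CH2Cl2, NaHCO3, rt) rejoins the route at 13.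

Step 4. Deprotonation at thiazole C5 or at the side-chain CH2 next to C2, migration of the halogen, or enolisation of the Weinreb amide may compete with clean exchange and acylation. The fallback avoids the aryllithium and sets out from 4. Hydroboration with 9-BBN and coupling (PdCl2(dppf), K3PO4, DMF, 50 °C) with commercial ethyl 2-bromo-1,3-thiazole-4-carboxylate should give ethyl 2-[(6S)-6-{[tert-butyl(dimethyl)silyl]oxy}heptyl]-1,3-thiazole-4-carboxylate F6. Crossed Claisen condensation with the lithium enolate of methyl methoxyacetate (LiN(i-Pr)2, THF, −78 °C) should give methyl 3-{2-[(6S)-6-{[tert-butyl(dimethyl)silyl]oxy}heptyl]-1,3-thiazol-4-yl}-2-methoxy-3-oxopropanoate F7. Krapcho demethoxycarbonylation (LiCl, wet DMSO, 130 °C) rejoins the route at 10.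

Further compounds
F1 | step 8 | 1-{2-[(6S)-6-{[tert-butyl(dimethyl)silyl]oxy}heptyl]-1,3-thiazol-4-yl}-2-methoxybutane-1,3-dione | CC(=O)C(OC)C(=O)c1csc(CCCCC[C@H](C)O[Si](C)(C)C(C)(C)C)n1
F2 | step 8 | methyl 6-{2-[(6S)-6-{[tert-butyl(dimethyl)silyl]oxy}heptyl]-1,3-thiazol-4-yl}-5-methoxy-2,4,6-trioxohexanoate | COC(=O)C(=O)CC(=O)C(OC)C(=O)c1csc(CCCCC[C@H](C)O[Si](C)(C)C(C)(C)C)n1
F3 | step 8 | methyl 6-{2-[(6S)-6-{[tert-butyl(dimethyl)silyl]oxy}heptyl]-1,3-thiazol-4-yl}-4-hydroxy-5-methoxypyridine-2-carboxylate | COC(=O)c1cc(O)c(OC)c(-c2csc(CCCCC[C@H](C)O[Si](C)(C)C(C)(C)C)n2)n1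
F4 | step 6 | methyl (2S)-2-[(tert-butoxycarbonyl)amino]-4-oxobutanoate | COC(=O)[C@H](CC=O)NC(=O)OC(C)(C)C
F5 | step 6 | methyl (2S)-2-[(tert-butoxycarbonyl)amino]-6-{2-[(6S)-6-{[tert-butyl(dimethyl)silyl]oxy}heptyl]-1,3-thiazol-4-yl}-4-hydroxy-5-methoxy-6-oxohexanoate | COC(=O)[C@H](CC(O)C(OC)C(=O)c1csc(CCCCC[C@H](C)O[Si](C)(C)C(C)(C)C)n1)NC(=O)OC(C)(C)C
F6 | step 4 | ethyl 2-[(6S)-6-{[tert-butyl(dimethyl)silyl]oxy}heptyl]-1,3-thiazole-4-carboxylate | CCOC(=O)c1csc(CCCCC[C@H](C)O[Si](C)(C)C(C)(C)C)n1
F7 | step 4 | methyl 3-{2-[(6S)-6-{[tert-butyl(dimethyl)silyl]oxy}heptyl]-1,3-thiazol-4-yl}-2-methoxy-3-oxopropanoate | COC(=O)C(OC)C(=O)c1csc(CCCCC[C@H](C)O[Si](C)(C)C(C)(C)C)n1
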